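The numbers in the tables are simulated on assumed constants, noise included.

If each protic impurity takes one starting material, any charge missing beyond [protic impurity]/[starting material] went some other way, and two runs can show how that loss moves with heat.

| flask | starting material | partner | protic impurity | temperature | remark | time |
|---|---|---|---|---|---|---|
| Monday's | 0.80 M | 0.76 M | 0.020 M | 30 °C | run made earlier |  |
| Saturday's | 0.80 M | 0.76 M | 0.080 M | 65 °C | run made earlier |  |
| theta | 0.80 M | 0.760 M | 0.0400 M | 35 °C |  | 2.0 min |
| beta | 0.80 M | 0.760 M | 0.0400 M | 65 °C |  | 2.0 min |
| epsilon | 0.80 M | 0.760 M | 0.0400 M | 95 °C |  | 2.0 min |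

- Monday's (time / s: target / %, starting material / %): 15.0: 54, 40; 30.0: 68, 28; 40.0: 73, 18; 60.0: 79, 18; 80.0: 81, 14
- Saturday's (time / s: target / %, starting material / %): 10.0: 79, 0; 12.0: 77, 0; 20.0: 80, 0

(readings scatter by 1.5 percentage points)

1. the flask with the highest amount of target, in percent of the starting material charged ("all alike" if they lie within 1.5 percentage points) (theta / beta / epsilon / all alike)
2. final target, as a percentage of the starting material charged, in theta
3. final target, as a percentage of the starting material charged, in beta
4. final target, as a percentage of the starting material charged, in epsilon

- the numbers in the tables scatter by 1.5 percentage points (one standard deviation)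

I call the gap what target and starting material together fail to account for. At the last readings it is 5.00% on Monday and 20.0% on Saturday. On my one-for-one assumption the impurity accounts for 2.50% of the starting material charged on Monday and 10.0% on Saturday. The rest, divided by target, is my toll, the inverse of a selectivity factor: 0.0309 on Monday and 0.125 on Saturday.

The weak link is Monday's remainder: 2.5 percentage points, from a gap whose own scatter is 2.1 points. So I replace each curve by its mean. The mean of Monday's 5 gaps is 5.40%, uncertain by 0.95 points, beside a mean target of 71.0%, so the toll reads 0.0408. Saturday's 3 readings give 0.144.

The two runs differ in impurity as well as temperature, so it is my assumption that subtracting the impurity's share leaves a toll that follows an Arrhenius line, whose slope is the toll energy 30.7 kJ/mol. It gives a toll of 0.0498 in theta and 0.351 in epsilon, while beta sits at Saturday's temperature. After the impurity's 5.00%, target is the remainder over one plus the toll: 83.0% in beta and 70.3% in epsilon.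

Theta's ceiling is 90.5%, less what is unused. If starting material falls as one over time, Monday's 14% at 80.0 s becomes 9.33% at 2.0 min, but theta is warmer, so I commit to the middle, 85.8%, with theta on top.

The forecast differs: 85% in theta, 90% in beta and 89.5% in epsilon, with beta on top and epsilon carrying “a slight risk of unseen thermal loss”.

The flasks give 86.9% in theta, 82.9% in beta and 73.6% in epsilon, so theta holds most. Epsilon holds 22.0% of side product beside 73.6% of target.

    partner → decomposed reagent (k = 2.40 × 10⁻⁴ /s, Ea = 97.0 kJ/mol)
    starting material → side product (k = 0.00270 /s, Ea = 99.0 kJ/mol)
    starting material + partner → target (k = 0.170 /M/s, Ea = 68.0 kJ/mol)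
    starting material + protic impurity → quenched substrate (k = 0.240 /M/s, Ea = 67.0 kJ/mol)
    (constants at 35 °C)

That ratio is 0.299, against the 0.351 reckoned with the toll energy. Carried down to a neighbour of theta kept at 10 °C, the same toll energy gives 0.0173. That neighbour holds 0.636% of side product beside 57.6% of target, a ratio of 0.0110.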